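## Retrosynthetic overview
1. Neocryptomerin comes from a single BCl3 deprotection (one 5-OMe, two OBn) of the fully assembled biflavone ether. Unit 1 is the 7-methoxyflavone and unit 2 is the 6-aryloxyflavone.
2. Ring C of unit 1 is cut twice: at O1–C8a (enolate SNAr on an aryl fluoride) and at C2–C3 (the key bond).
3. The key C2–C3 bond joins an acyl anion equivalent (the Breslow enaminol of the unit 2 aryl aldehyde) to the α-bromo ketone of ring A of unit 1. The aldehyde carbon and the CH2Br carbon are both electrophiles as bought.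
4. The aldehyde comes from Cu-catalysed C6–O coupling of 6-iodo-7,4'-di-O-benzylapigenin with 4-hydroxybenzaldehyde. The bromo ketone comes from Friedel–Crafts acylation of 1-fluoro-3,5-dimethoxybenzene.
5. Ring order: rings A, B and C of unit 2 arrive intact in apigenin, and rings A and B of unit 1 are bought arenes. The only ring built is ring C of unit 1, in the key step.

Assumption: the target has no stereocentre and no hindered axis (its SMILES carries no stereo descriptors), so it is made as the single achiral compound drawn.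

## Route

Step 1
Reactants: 1 apigenin (5,7-dihydroxy-2-(4-hydroxyphenyl)-4H-chromen-4-one)
Product: 2 7-(benzyloxy)-2-[4-(benzyloxy)phenyl]-5-hydroxy-4H-chromen-4-one (7,4'-di-O-benzylapigenin)
Conditions: BnBr (2.2 equiv), K2CO3 (2.5 equiv), DMF, 25 → 50 °C
Reagents that add atoms: benzyl bromide, BrCc1ccccc1
Why: Williamson ether synthesis in which the acidic 7-OH and 4'-OH are alkylated while the 5-OH, hydrogen-bonded to C4=O, stays free; no stereocentre is formed.

Step 2
Reactants: 2 7,4'-di-O-benzylapigenin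
Product: 3 7-(benzyloxy)-2-[4-(benzyloxy)phenyl]-5-hydroxy-6-iodo-4H-chromen-4-one
Conditions: BnMe3N·ICl2 (1.05 equiv), CaCO3, CH2Cl2/MeOH (5:2), rt, dark
Reagents that add atoms: benzyltrimethylammonium dichloroiodate, C[N+](C)(C)Cc1ccccc1.Cl[I-]Cl
Why: Electrophilic aromatic iodination in which the free 5-OH directs to its ortho position C6 (5-hydroxy-7-alkoxyflavones iodinate at C6, only 5-O-alkylated ones at C8), with CaCO3 removing the HCl.

Step 3
Reactants: 3 6-iodo-7,4'-di-O-benzylapigenin; 4 4-hydroxybenzaldehyde (2 equiv)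
Product: 5 4-({7-(benzyloxy)-2-[4-(benzyloxy)phenyl]-5-hydroxy-4-oxo-4H-chromen-6-yl}oxy)benzaldehyde
Conditions: CuI (20 mol%), picolinic acid (40 mol%), K3PO4 (3 equiv), DMSO, 100 °C, Ar
Reagents that add atoms: none
Why: Ullmann-type Cu-catalysed diaryl ether synthesis with the ligand/base pair developed for ortho-hindered partners, supported by the known Cu-mediated C–O substitution of C6 halides of 5-hydroxyflavones by alkoxides.

Step 4
Reactants: 6 1-fluoro-3,5-dimethoxybenzene; 7 bromoacetyl bromide
Product: 8 2-bromo-1-(2-fluoro-4,6-dimethoxyphenyl)ethan-1-one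
Conditions: AlCl3 (1.2 equiv), CH2Cl2, −10 → 0 °C, 1 h
Reagents that add atoms: none
Why: Friedel–Crafts acylation that goes para to one OMe and ortho to the other, next to the small fluorine rather than between the two OMe groups, with the low temperature suppressing AlCl3 demethylation.

Step 5 (key step)
Reactants: 5 4-(flavon-6-yloxy)benzaldehyde; 8 2-bromo-1-(2-fluoro-4,6-dimethoxyphenyl)ethan-1-one (1.2 equiv)
Product: 11 7-(benzyloxy)-2-[4-(benzyloxy)phenyl]-6-[4-(5,7-dimethoxy-4-oxo-4H-chromen-2-yl)phenoxy]-5-hydroxy-4H-chromen-4-one, via Breslow enaminol 9 (not isolated), via fluoroaryl 1,3-diketone 10 (not isolated)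
Conditions: 3-benzyl-5-(2-hydroxyethyl)-4-methylthiazolium chloride (25 mol%), Cs2CO3 (3.5 equiv), THF, 45 °C, Ar, 8 added over 6 h; then DMF added, THF distilled off, 100 °C, 6 h (one pot)
Reagents that add atoms: none
Why: Proposed new method: the deprotonated thiazolium salt adds to the formyl group of 5 and proton transfer gives Breslow enaminol 9, an acyl anion equivalent whose former carbonyl carbon displaces bromide from the CH2Br carbon of 8 by SN2 (two carbons that are both electrophilic in the reagents are joined, and the F/OMe-flanked ketone of 8 is shielded from competing 1,2-addition); collapse releases the catalyst and diketone 10, whose caesium enolate oxygen then closes ring C of unit 1 by intramolecular SNAr on the ortho C–F bond activated by the aryl ketone; the closest known reaction types are the NHC-catalysed nucleophilic acylation of phenacyl and benzhydryl halides with aromatic aldehydes and the base-mediated cyclisation of 1-(2-haloaryl)-1,3-diketones to chromones, merged here in one pot on a late-stage substrate, and no stereocentre is formed.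

Step 6
Reactants: 11 protected biflavone ether
Product: 12 neocryptomerin (6-[4-(5-hydroxy-7-methoxy-4-oxo-4H-chromen-2-yl)phenoxy]-5,7-dihydroxy-2-(4-hydroxyphenyl)-4H-chromen-4-one)
Conditions: BCl3 (10 equiv, 1 M in CH2Cl2), pentamethylbenzene (6 equiv), CH2Cl2, −78 °C (1 h) → rt (3 h); aqueous work-up
Reagents that add atoms: none
Why: Lewis-acid ether cleavage in which BCl3 strips both aryl benzyl ethers (pentamethylbenzene traps the benzyl cation and prevents C-benzylation) and, chelated between C4=O and the peri 5-OMe, cleaves only that methyl ether, leaving the unchelated 7-OMe and the diaryl ether untouched.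

## Compound list
1 | apigenin, 5,7-dihydroxy-2-(4-hydroxyphenyl)-4H-chromen-4-one | O=c1cc(-c2ccc(O)cc2)oc2cc(O)cc(O)c12 | starting material
2 | 7-(benzyloxy)-2-[4-(benzyloxy)phenyl]-5-hydroxy-4H-chromen-4-one | O=c1cc(-c2ccc(OCc3ccccc3)cc2)oc2cc(OCc3ccccc3)cc(O)c12 | intermediate
3 | 7-(benzyloxy)-2-[4-(benzyloxy)phenyl]-5-hydroxy-6-iodo-4H-chromen-4-one | O=c1cc(-c2ccc(OCc3ccccc3)cc2)oc2cc(OCc3ccccc3)c(I)c(O)c12 | intermediate
4 | 4-hydroxybenzaldehyde | O=Cc1ccc(O)cc1 | starting material
5 | 4-({7-(benzyloxy)-2-[4-(benzyloxy)phenyl]-5-hydroxy-4-oxo-4H-chromen-6-yl}oxy)benzaldehyde | O=Cc1ccc(Oc2c(OCc3ccccc3)cc3oc(-c4ccc(OCc5ccccc5)cc4)cc(=O)c3c2O)cc1 | intermediate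
6 | 1-fluoro-3,5-dimethoxybenzene | COc1cc(F)cc(OC)c1 | starting material
7 | bromoacetyl bromide | O=C(Br)CBr | starting material
8 | 2-bromo-1-(2-fluoro-4,6-dimethoxyphenyl)ethan-1-one | COc1cc(F)c(C(=O)CBr)c(OC)c1 | intermediate
9 | Breslow enaminol: 3-benzyl-5-(2-hydroxyethyl)-4-methyl-2-[hydroxy(aryl)methylidene]-2,3-dihydrothiazole, aryl = the 4-(flavon-6-yloxy)phenyl group of 5 | OC(=C1SC(CCO)=C(C)N1Cc1ccccc1)c1ccc(Oc2c(OCc3ccccc3)cc3oc(-c4ccc(OCc5ccccc5)cc4)cc(=O)c3c2O)cc1 | intermediate
10 | 1-(2-fluoro-4,6-dimethoxyphenyl)-3-[4-({7-(benzyloxy)-2-[4-(benzyloxy)phenyl]-5-hydroxy-4-oxo-4H-chromen-6-yl}oxy)phenyl]propane-1,3-dione | COc1cc(F)c(C(=O)CC(=O)c2ccc(Oc3c(OCc4ccccc4)cc4oc(-c5ccc(OCc6ccccc6)cc5)cc(=O)c4c3O)cc2)c(OC)c1 | intermediate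
11 | 7-(benzyloxy)-2-[4-(benzyloxy)phenyl]-6-[4-(5,7-dimethoxy-4-oxo-4H-chromen-2-yl)phenoxy]-5-hydroxy-4H-chromen-4-one | COc1cc(OC)c2c(=O)cc(-c3ccc(Oc4c(OCc5ccccc5)cc5oc(-c6ccc(OCc7ccccc7)cc6)cc(=O)c5c4O)cc3)oc2c1 | intermediate
12 | neocryptomerin | COc1cc(O)c2c(=O)cc(-c3ccc(Oc4c(O)cc5oc(-c6ccc(O)cc6)cc(=O)c5c4O)cc3)oc2c1 | target

## Step count and risks
Total steps: 6. Longest linear sequence: 5 (steps 1, 2, 3, 5 and 6, from apigenin); step 4 is a one-step side branch.

**The Ullmann coupling (step 3).**
- Risk: C6–I is electron-rich and flanked on both sides, and the phenol partner is electron-poor. Protodeiodination back to 2 is the likely failure.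
- Fallback: it sets out from 3 and inverts the roles of the two ether partners.
- Cu-catalysed hydroxylation (CuI, 8-hydroxyquinoline, KOH, DMSO/H2O, 100 °C, Ar) gives 7-(benzyloxy)-2-[4-(benzyloxy)phenyl]-5,6-dihydroxy-4H-chromen-4-one F1.
- The 6-OH of F1 (the 5-OH is chelated) then attacks 4-fluorobenzaldehyde in an SNAr reaction (K2CO3, DMF, 110 °C, Ar).
- This comes back to the route at 5 and costs one more step.

**The Friedel–Crafts bromoacetylation (step 4).**
- Risk: AlCl3 may cleave the OMe next to the new ketone, may scramble Br for Cl at the α-carbon, or may give some of the 4-fluoro-2,6-dimethoxy isomer.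
- Fallback: it sets out from 6 and separates C–C bond formation from halogenation.
- Acetyl chloride with SnCl4 in CH2Cl2 at −20 °C gives 1-(2-fluoro-4,6-dimethoxyphenyl)ethan-1-one F2, which is freed of isomers by crystallisation.
- F2 is then α-brominated with CuBr2 (2 equiv) in refluxing EtOAc/CHCl3, coming back to the route at 8.

**The key coupling and ring closure (step 5).**
- Risk: the catalyst can be alkylated by 8. The 5-OH of unit 2 or the enolate of 10 can be alkylated by 8. The large, fairly electron-rich aldehyde 5 may form its enaminol slowly.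
- Fallback: it sets out from 8 and keeps the same polarity-reversed C2–C3 bond. The bond is made on a small, electron-poor aldehyde, and the fragment union becomes a C–O bond formation.
- 4-Fluorobenzaldehyde (2 equiv) and 8 react under the same thiazolium chloride/Cs2CO3 conditions. The sequence passes through 3-benzyl-2-[(4-fluorophenyl)(hydroxy)methylidene]-5-(2-hydroxyethyl)-4-methyl-2,3-dihydrothiazole F3 and 1-(2-fluoro-4,6-dimethoxyphenyl)-3-(4-fluorophenyl)propane-1,3-dione F4. It ends at 2-(4-fluorophenyl)-5,7-dimethoxy-4H-chromen-4-one F5.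
- The 4'-fluorine of F5, activated by the chromone, is then displaced by the 6-OH of F1 (drawn from 3 as described above) with Cs2CO3 in DMSO at 130 °C.
- This comes back to the route at 11.

## Further compounds
F1 | step 3 | 7-(benzyloxy)-2-[4-(benzyloxy)phenyl]-5,6-dihydroxy-4H-chromen-4-one | O=c1cc(-c2ccc(OCc3ccccc3)cc2)oc2cc(OCc3ccccc3)c(O)c(O)c12
F2 | step 4 | 1-(2-fluoro-4,6-dimethoxyphenyl)ethan-1-one | COc1cc(F)c(C(C)=O)c(OC)c1
F3 | step 5 | 3-benzyl-2-[(4-fluorophenyl)(hydroxy)methylidene]-5-(2-hydroxyethyl)-4-methyl-2,3-dihydrothiazole | OC(=C1SC(CCO)=C(C)N1Cc1ccccc1)c1ccc(F)cc1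
F4 | step 5 | 1-(2-fluoro-4,6-dimethoxyphenyl)-3-(4-fluorophenyl)propane-1,3-dione | COc1cc(F)c(C(=O)CC(=O)c2ccc(F)cc2)c(OC)c1
F5 | step 5 | 2-(4-fluorophenyl)-5,7-dimethoxy-4H-chromen-4-one | COc1cc(OC)c2c(=O)cc(-c3ccc(F)cc3)oc2c1
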